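## Retrosynthetic overview

1. Target 26 comes from its nonamethyl derivative 24 by global O-demethylation; 24 comes from the C3 acid 19 and the (S)-lactate 23 by Mitsunobu esterification with inversion.
2. The caffeoyl-lactate arm on C4 comes from enol ester 17 by asymmetric hydrogenation; 17 comes from aryl chloride 13 and acyloxyacrylate 16 by a Heck reaction.
3. Ring B (the dihydrofuran) is the only ring that is made; all benzene rings are bought. It is closed last, from the open β-hydroxy ester 6, by a C7a≡C7 aryne that takes up O1 at C7a and a hydroxyl at C7.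
4. Enabling feature: ring A carries oxygen on two neighbouring carbons, C7a (ring oxygen O1) and C7 (phenol), and C7a is ortho to C3a, whose C3–C2 chain holds O1. The tether on the C3a side of the triple bond sends O1 to C7a (five-membered ring only) and leaves the carbanion at C7, on the C6–H side, for oxygenation.
5. Compound 6 comes from β-keto ester 5 by asymmetric transfer hydrogenation (fixes C2); 5 comes from arylacetate 2 and aroyl chloride 3 by Claisen acylation.

Key step: step 4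

Assumption: the target is read as the trans-(2S,3S)-dihydrobenzofuran with both lactate centres (R); compounds 1, 3, 14, 15, 20 and 21 are taken as commercial.

## Route

Step 1
Reactants: 1 2-(2-chloro-6-fluorophenyl)acetic acid
Product: 2 tert-butyl 2-(2-chloro-6-fluorophenyl)acetate
Conditions: tert-butyl 2,2,2-trichloroacetimidate, BF3·OEt2 (cat.), CH2Cl2/cyclohexane, 25 °C
Reagents that add atoms: tert-butyl 2,2,2-trichloroacetimidate, CC(C)(C)OC(=N)C(Cl)(Cl)Cl
Why: Acid-catalysed tert-butyl transfer from the trichloroacetimidate (imidate esterification) should give the hindered ester that later resists organolithium addition and is cleaved by acid in the presence of methyl esters; no stereocentre is formed.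

Step 2
Reactants: 2 tert-butyl 2-(2-chloro-6-fluorophenyl)acetate; 3 3,4-dimethoxybenzoyl chloride
Product: 5 tert-butyl 2-(2-chloro-6-fluorophenyl)-3-(3,4-dimethoxyphenyl)-3-oxopropanoate (racemic), via lithium ester enolate 4 (not isolated)
Conditions: LiN(SiMe3)2 (2.2 equiv), THF, −78 °C; then 3, −78 to 0 °C; aq. NH4Cl
Reagents that add atoms: none
Why: Crossed Claisen C-acylation of the ester enolate by the aroyl chloride, with the second equivalent of base taking up the more acidic β-keto ester so that it is not acylated again; the α-centre is racemic and is erased later.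

Step 3
Reactants: 5 tert-butyl 2-(2-chloro-6-fluorophenyl)-3-(3,4-dimethoxyphenyl)-3-oxopropanoate
Product: 6 tert-butyl (3S)-2-(2-chloro-6-fluorophenyl)-3-(3,4-dimethoxyphenyl)-3-hydroxypropanoate (both C2 epimers)
Conditions: RuCl(p-cymene)[(S,S)-TsDPEN] (2 mol %), HCO2H/Et3N (5:2), DMF, 40 °C
Reagents that add atoms: none
Why: Noyori asymmetric transfer hydrogenation of the aryl ketone, in which the (S,S)-diamine catalyst is expected by analogy with acetophenone-type ketones to deliver hydride so that the carbinol is (S) (catalyst control through the CH/π contact with the dimethoxyphenyl ring); the configuration at C2 of the propanoate does not matter because it is erased in step 4.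

Step 4
Reactants: 6 tert-butyl (3S)-2-(2-chloro-6-fluorophenyl)-3-(3,4-dimethoxyphenyl)-3-hydroxypropanoate
Product: 11 tert-butyl (2S)-4-chloro-2-(3,4-dimethoxyphenyl)-7-hydroxy-2,3-dihydro-1-benzofuran-3-carboxylate (C3 epimer mixture), via trilithiated fluoroarene 7 (not isolated), via aryne dianion 8 (not isolated), via 7-lithio enolate 9 (not isolated), via aryl trimethoxyborate 10 (not isolated)
Conditions: sec-BuLi (3.3 equiv), THF, −78 °C, then −30 °C; B(OMe)3, −78 to 0 °C; AcOH, 30% aq. H2O2, 0 to 25 °C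
Reagents that add atoms: hydrogen peroxide, OO
Why: Three equivalents of sec-BuLi should convert 6 into the chelated β-oxido ester enolate (a Fráter–Seebach-type dianion, which blocks retro-aldol cleavage and holds the enolate oxygen on the side away from ring A) and then lithiate C7–H ortho to fluorine (7); loss of LiF on warming should give the C7a≡C7 aryne 8. The closest known reaction type is the benzyne cyclisation of a tethered alkoxide followed by electrophilic trapping of the new aryllithium, here by borylation and oxidation. Ring B closes by in-plane attack of the C2 alkoxide oxygen on C7a (five-membered, exo-type addition to the aryne); attack at C7 would need a meta-bridged ring and the enolate carbon C3 could only form a three-membered ring, so O1–C7a is the only tethered closure. The carbanion of 9 therefore sits at C7, and B(OMe)3 then H2O2 place the second oxygen there, so the aryne takes up O1 at C7a and OH at C7 in one flask, the side of each addition being fixed by the tether on C3a rather than by electronic bias. No new stereocentre is created at C2, whose carbinol configuration from step 3 is carried through with retention because only its O–H bond is replaced by O–C7a; C3 passes through the planar enolate, so both epimers of 6 converge and C3 is set in step 5. The step needs lithiation ortho to F rather than ortho to Cl or on the dimethoxyphenyl ring, which the far stronger acidifying effect of fluorine should secure, and amine-free conditions keep 9 from being protonated before borylation.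

Step 5
Reactants: 11 tert-butyl (2S)-4-chloro-2-(3,4-dimethoxyphenyl)-7-hydroxy-2,3-dihydro-1-benzofuran-3-carboxylate
Product: 13 tert-butyl (2S,3S)-4-chloro-2-(3,4-dimethoxyphenyl)-7-methoxy-2,3-dihydro-1-benzofuran-3-carboxylate, via O-methylated C3 epimer mixture 12 (not isolated)
Conditions: MeI, K2CO3, acetone, 25 °C; filter, evaporate; DBU, toluene, 60 °C
Reagents that add atoms: iodomethane, CI
Why: Williamson O-methylation of the phenol followed by base-mediated epimerisation through the C3 ester enolate, which should funnel both epimers into the thermodynamically preferred trans ester, so that C3 (S) is set by thermodynamic control relative to the fixed C2 (S) centre.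

Step 6
Reactants: 14 methyl pyruvate; 15 (2E)-3-(3,4-dimethoxyphenyl)prop-2-enoyl chloride
Product: 16 methyl 2-{[(2E)-3-(3,4-dimethoxyphenyl)prop-2-enoyl]oxy}prop-2-enoate
Conditions: Et3N, DMAP (cat.), CH2Cl2, 0 °C
Reagents that add atoms: none
Why: O-acylation of the pyruvate enolate (enol ester formation) should give the captodative acrylate that already carries the protected caffeoyl group; no stereocentre is formed.

Step 7
Reactants: 13 tert-butyl (2S,3S)-4-chloro-2-(3,4-dimethoxyphenyl)-7-methoxy-2,3-dihydro-1-benzofuran-3-carboxylate; 16 methyl 2-{[(2E)-3-(3,4-dimethoxyphenyl)prop-2-enoyl]oxy}prop-2-enoate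
Product: 17 tert-butyl (2S,3S)-4-[(1Z)-2-{[(2E)-3-(3,4-dimethoxyphenyl)prop-2-enoyl]oxy}-3-methoxy-3-oxoprop-1-en-1-yl]-2-(3,4-dimethoxyphenyl)-7-methoxy-2,3-dihydro-1-benzofuran-3-carboxylate
Conditions: Pd2(dba)3 (2.5 mol %), [HP(t-Bu)3]BF4 (10 mol %), Cy2NMe, 1,4-dioxane, 100 °C
Reagents that add atoms: none
Why: Mizoroki–Heck arylation of the terminal 1,1-disubstituted alkene of 16 by the aryl chloride, for which the bulky electron-rich trialkylphosphine is the established activator, while the internal cinnamate alkene is far less reactive; no stereocentre is formed and either enol ester geometry serves step 8.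

Step 8
Reactants: 17 tert-butyl (2S,3S)-4-[(1Z)-2-{[(2E)-3-(3,4-dimethoxyphenyl)prop-2-enoyl]oxy}-3-methoxy-3-oxoprop-1-en-1-yl]-2-(3,4-dimethoxyphenyl)-7-methoxy-2,3-dihydro-1-benzofuran-3-carboxylate
Product: 18 tert-butyl (2S,3S)-4-[(2R)-2-{[(2E)-3-(3,4-dimethoxyphenyl)prop-2-enoyl]oxy}-3-methoxy-3-oxopropyl]-2-(3,4-dimethoxyphenyl)-7-methoxy-2,3-dihydro-1-benzofuran-3-carboxylate
Conditions: [Rh(cod)((R,R)-Et-DuPhos)]BF4 (2 mol %), H2 (4 bar), MeOH, 25 °C
Reagents that add atoms: none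
Why: Rhodium-bisphospholane asymmetric hydrogenation of an α-acyloxy acrylate, in which chelation of the enol ester carbonyl to rhodium should restrict reduction to this alkene and the (R,R)-ligand is expected to set the (R)-acyloxy centre by catalyst control, leaving the non-chelating cinnamate alkene and the benzylic C2–O bond untouched.

Step 9
Reactants: 18 tert-butyl (2S,3S)-4-[(2R)-2-{[(2E)-3-(3,4-dimethoxyphenyl)prop-2-enoyl]oxy}-3-methoxy-3-oxopropyl]-2-(3,4-dimethoxyphenyl)-7-methoxy-2,3-dihydro-1-benzofuran-3-carboxylate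
Product: 19 (2S,3S)-4-[(2R)-2-{[(2E)-3-(3,4-dimethoxyphenyl)prop-2-enoyl]oxy}-3-methoxy-3-oxopropyl]-2-(3,4-dimethoxyphenyl)-7-methoxy-2,3-dihydro-1-benzofuran-3-carboxylic acid
Conditions: CF3CO2H, CH2Cl2, 0 to 25 °C
Reagents that add atoms: none
Why: Acidolysis of the tert-butyl ester by alkyl–oxygen cleavage should free only the C3 acid, since methyl esters, the acyloxy ester and aryl methyl ethers are stable to these conditions; no stereocentre is touched.

Step 10
Reactants: 20 4-bromo-1,2-dimethoxybenzene; 21 methyl (2S)-oxirane-2-carboxylate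
Product: 23 methyl (2S)-3-(3,4-dimethoxyphenyl)-2-hydroxypropanoate, via arylmagnesium bromide 22 (not isolated)
Conditions: Mg, THF, 25 °C; then CuI (10 mol %), 21, −40 to −20 °C; aq. NH4Cl
Reagents that add atoms: none
Why: Copper-catalysed ring opening of the glycidate by the aryl Grignard reagent at the unsubstituted epoxide carbon, faster than ester addition at low temperature; the stereocentre of 21 is not involved and is carried over as (S).

Step 11
Reactants: 19 (2S,3S)-4-[(2R)-2-{[(2E)-3-(3,4-dimethoxyphenyl)prop-2-enoyl]oxy}-3-methoxy-3-oxopropyl]-2-(3,4-dimethoxyphenyl)-7-methoxy-2,3-dihydro-1-benzofuran-3-carboxylic acid; 23 methyl (2S)-3-(3,4-dimethoxyphenyl)-2-hydroxypropanoate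
Product: 24 (2R)-3-(3,4-dimethoxyphenyl)-1-methoxy-1-oxopropan-2-yl (2S,3S)-4-[(2R)-2-{[(2E)-3-(3,4-dimethoxyphenyl)prop-2-enoyl]oxy}-3-methoxy-3-oxopropyl]-2-(3,4-dimethoxyphenyl)-7-methoxy-2,3-dihydro-1-benzofuran-3-carboxylate
Conditions: PPh3, DIAD, THF, 0 to 25 °C
Reagents that add atoms: none
Why: Mitsunobu esterification, in which the carboxylate of 19 displaces the activated α-hydroxy ester oxygen by SN2 so that (S)-23 gives the (R)-ester by inversion, and the C3 acid is never turned into an acylating agent and so should not epimerise.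

Step 12
Reactants: 24 (2R)-3-(3,4-dimethoxyphenyl)-1-methoxy-1-oxopropan-2-yl (2S,3S)-4-[(2R)-2-{[(2E)-3-(3,4-dimethoxyphenyl)prop-2-enoyl]oxy}-3-methoxy-3-oxopropyl]-2-(3,4-dimethoxyphenyl)-7-methoxy-2,3-dihydro-1-benzofuran-3-carboxylate
Product: 26 (2R)-3-[(2S,3S)-3-{[(1R)-1-carboxy-2-(3,4-dihydroxyphenyl)ethoxy]carbonyl}-2-(3,4-dihydroxyphenyl)-7-hydroxy-2,3-dihydro-1-benzofuran-4-yl]-2-{[(2E)-3-(3,4-dihydroxyphenyl)prop-2-enoyl]oxy}propanoic acid, via nonakis(trimethylsilyl) derivative 25 (not isolated)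
Conditions: Me3SiI, quinoline, 140 °C; then 1 M aq. HCl, 25 °C
Reagents that add atoms: none
Why: Silyl iodide dealkylation, in which iodide attacks the methyl groups of the seven aryl methyl ethers and two methyl esters by SN2 much faster than the secondary ester carbons, quinoline buffering the acid, and hydrolysis of the silyl ethers and esters should release the target with all four stereocentres unchanged.

## Compound list

1 | 2-(2-chloro-6-fluorophenyl)acetic acid | OC(=O)Cc1c(F)cccc1Cl | starting material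
2 | tert-butyl 2-(2-chloro-6-fluorophenyl)acetate | CC(C)(C)OC(=O)Cc1c(F)cccc1Cl | intermediate
3 | 3,4-dimethoxybenzoyl chloride | COc1ccc(cc1OC)C(Cl)=O | starting material
4 | lithium enolate of 2 | CC(C)(C)OC(O[Li])=Cc1c(F)cccc1Cl | intermediate
5 | tert-butyl 2-(2-chloro-6-fluorophenyl)-3-(3,4-dimethoxyphenyl)-3-oxopropanoate (racemic) | CC(C)(C)OC(=O)C(c1c(F)cccc1Cl)C(=O)c1ccc(OC)c(OC)c1 | intermediate
6 | tert-butyl (3S)-2-(2-chloro-6-fluorophenyl)-3-(3,4-dimethoxyphenyl)-3-hydroxypropanoate (both C2 epimers) | CC(C)(C)OC(=O)C(c1c(F)cccc1Cl)[C@H](O)c1ccc(OC)c(OC)c1 | intermediate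
7 | trilithio species from 6: lithium alkoxide, lithium ester enolate and aryllithium ortho to fluorine | CC(C)(C)OC(O[Li])=C(c1c(F)c([Li])ccc1Cl)[C@H](O[Li])c1ccc(OC)c(OC)c1 | intermediate
8 | aryne (triple bond between the former C–F and C–Li carbons) carrying the lithium alkoxide and lithium ester enolate | CC(C)(C)OC(O[Li])=C(C1=C(Cl)C=CC#C1)[C@H](O[Li])c1ccc(OC)c(OC)c1 | intermediate
9 | 7-lithio-4-chloro-2-(3,4-dimethoxyphenyl)-2,3-dihydro-1-benzofuran as the C3 lithium ester enolate (tert-butyl ester) | Clc1ccc([Li])c2c1C(=C(O[Li])OC(C)(C)C)[C@@H](c1ccc(OC)c(OC)c1)O2 | intermediate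
10 | lithium C7-aryl trimethoxyborate of 9 (C3 lithium ester enolate) | Clc1ccc([B-](OC)(OC)OC)c2c1C(=C(O[Li])OC(C)(C)C)[C@@H](c1ccc(OC)c(OC)c1)O2.[Li+] | intermediate
11 | tert-butyl (2S)-4-chloro-2-(3,4-dimethoxyphenyl)-7-hydroxy-2,3-dihydro-1-benzofuran-3-carboxylate (C3 epimer mixture) | Clc1ccc(O)c2c1C(C(=O)OC(C)(C)C)[C@@H](c1ccc(OC)c(OC)c1)O2 | intermediate
12 | tert-butyl (2S)-4-chloro-2-(3,4-dimethoxyphenyl)-7-methoxy-2,3-dihydro-1-benzofuran-3-carboxylate (C3 epimer mixture) | Clc1ccc(OC)c2c1C(C(=O)OC(C)(C)C)[C@@H](c1ccc(OC)c(OC)c1)O2 | intermediate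
13 | tert-butyl (2S,3S)-4-chloro-2-(3,4-dimethoxyphenyl)-7-methoxy-2,3-dihydro-1-benzofuran-3-carboxylate | Clc1ccc(OC)c2c1[C@H](C(=O)OC(C)(C)C)[C@@H](c1ccc(OC)c(OC)c1)O2 | intermediate
14 | methyl pyruvate | CC(=O)C(=O)OC | starting material
15 | (2E)-3-(3,4-dimethoxyphenyl)prop-2-enoyl chloride | COc1ccc(/C=C/C(Cl)=O)cc1OC | starting material
16 | methyl 2-{[(2E)-3-(3,4-dimethoxyphenyl)prop-2-enoyl]oxy}prop-2-enoate | C=C(OC(=O)/C=C/c1ccc(OC)c(OC)c1)C(=O)OC | intermediate
17 | tert-butyl (2S,3S)-4-[(1Z)-2-{[(2E)-3-(3,4-dimethoxyphenyl)prop-2-enoyl]oxy}-3-methoxy-3-oxoprop-1-en-1-yl]-2-(3,4-dimethoxyphenyl)-7-methoxy-2,3-dihydro-1-benzofuran-3-carboxylate | O=C(/C=C/c1ccc(OC)c(OC)c1)O/C(=C\c1ccc(OC)c2c1[C@H](C(=O)OC(C)(C)C)[C@@H](c1ccc(OC)c(OC)c1)O2)C(=O)OC | intermediate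
18 | tert-butyl (2S,3S)-4-[(2R)-2-{[(2E)-3-(3,4-dimethoxyphenyl)prop-2-enoyl]oxy}-3-methoxy-3-oxopropyl]-2-(3,4-dimethoxyphenyl)-7-methoxy-2,3-dihydro-1-benzofuran-3-carboxylate | O=C(/C=C/c1ccc(OC)c(OC)c1)O[C@H](Cc1ccc(OC)c2c1[C@H](C(=O)OC(C)(C)C)[C@@H](c1ccc(OC)c(OC)c1)O2)C(=O)OC | intermediate
19 | (2S,3S)-4-[(2R)-2-{[(2E)-3-(3,4-dimethoxyphenyl)prop-2-enoyl]oxy}-3-methoxy-3-oxopropyl]-2-(3,4-dimethoxyphenyl)-7-methoxy-2,3-dihydro-1-benzofuran-3-carboxylic acid | O=C(/C=C/c1ccc(OC)c(OC)c1)O[C@H](Cc1ccc(OC)c2c1[C@H](C(=O)O)[C@@H](c1ccc(OC)c(OC)c1)O2)C(=O)OC | intermediate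
20 | 4-bromo-1,2-dimethoxybenzene | COc1ccc(Br)cc1OC | starting material
21 | methyl (2S)-oxirane-2-carboxylate | COC(=O)[C@@H]1CO1 | starting material
22 | (3,4-dimethoxyphenyl)magnesium bromide | COc1ccc([Mg]Br)cc1OC | intermediate
23 | methyl (2S)-3-(3,4-dimethoxyphenyl)-2-hydroxypropanoate | COC(=O)[C@@H](O)Cc1ccc(OC)c(OC)c1 | intermediate
24 | (2R)-3-(3,4-dimethoxyphenyl)-1-methoxy-1-oxopropan-2-yl (2S,3S)-4-[(2R)-2-{[(2E)-3-(3,4-dimethoxyphenyl)prop-2-enoyl]oxy}-3-methoxy-3-oxopropyl]-2-(3,4-dimethoxyphenyl)-7-methoxy-2,3-dihydro-1-benzofuran-3-carboxylate | O=C(/C=C/c1ccc(OC)c(OC)c1)O[C@H](Cc1ccc(OC)c2c1[C@H](C(=O)O[C@H](Cc1ccc(OC)c(OC)c1)C(=O)OC)[C@@H](c1ccc(OC)c(OC)c1)O2)C(=O)OC | intermediate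
25 | nonakis(trimethylsilyl) derivative of 26 (seven aryl silyl ethers, two silyl esters) | O=C(/C=C/c1ccc(O[Si](C)(C)C)c(O[Si](C)(C)C)c1)O[C@H](Cc1ccc(O[Si](C)(C)C)c2c1[C@H](C(=O)O[C@H](Cc1ccc(O[Si](C)(C)C)c(O[Si](C)(C)C)c1)C(=O)O[Si](C)(C)C)[C@@H](c1ccc(O[Si](C)(C)C)c(O[Si](C)(C)C)c1)O2)C(=O)O[Si](C)(C)C | intermediate
26 | (2R)-3-[(2S,3S)-3-{[(1R)-1-carboxy-2-(3,4-dihydroxyphenyl)ethoxy]carbonyl}-2-(3,4-dihydroxyphenyl)-7-hydroxy-2,3-dihydro-1-benzofuran-4-yl]-2-{[(2E)-3-(3,4-dihydroxyphenyl)prop-2-enoyl]oxy}propanoic acid (CNP0201431.1) | O=C(/C=C/c1ccc(O)c(O)c1)O[C@H](Cc1ccc(O)c2c1[C@H](C(=O)O[C@H](Cc1ccc(O)c(O)c1)C(=O)O)[C@@H](c1ccc(O)c(O)c1)O2)C(=O)O | target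

## Step count and risks

Total step count: 12. Longest linear sequence: 10 (steps 1, 2, 3, 4, 5, 7, 8, 9, 11, 12).

Steps most likely to fail:

**Step 4.** The polyanionic sequence may go astray in several ways:
- competing lithiation on the dimethoxyphenyl ring;
- attack of the enolate oxygen on the aryne;
- β-elimination of the new aryl ether from the C3 enolate;
- protonation of the C7 aryllithium before borylation.

The fallback removes the ester enolate by working at the alcohol oxidation level. It sets out from 6 and returns at 12.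
- 6 would be reduced with LiAlH4 (THF, 0 °C) to (1S)-2-(2-chloro-6-fluorophenyl)-1-(3,4-dimethoxyphenyl)propane-1,3-diol F1.
- The primary hydroxyl would be silylated (t-BuMe2SiCl, imidazole, CH2Cl2) to give (1S)-3-{[tert-butyl(dimethyl)silyl]oxy}-2-(2-chloro-6-fluorophenyl)-1-(3,4-dimethoxyphenyl)propan-1-ol F2.
- The same aryne cyclisation, borylation and oxidation would be run with only the alkoxide present (sec-BuLi, 2.2 equiv, THF, −78 to −30 °C; B(OMe)3; AcOH, H2O2), to give (2S)-3-({[tert-butyl(dimethyl)silyl]oxy}methyl)-4-chloro-2-(3,4-dimethoxyphenyl)-2,3-dihydro-1-benzofuran-7-ol F3.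
- O-Methylation (MeI, K2CO3, acetone) would give tert-butyl{[(2S)-4-chloro-2-(3,4-dimethoxyphenyl)-7-methoxy-2,3-dihydro-1-benzofuran-3-yl]methoxy}dimethylsilane F4.
- Desilylation (Bu4NF, THF) would give [(2S)-4-chloro-2-(3,4-dimethoxyphenyl)-7-methoxy-2,3-dihydro-1-benzofuran-3-yl]methanol F5.
- Oxidation (TEMPO, PhI(OAc)2, MeCN/H2O) would give (2S)-4-chloro-2-(3,4-dimethoxyphenyl)-7-methoxy-2,3-dihydro-1-benzofuran-3-carboxylic acid F6.
- tert-Butylation as in step 1 would return the C3 epimer mixture 12, which the DBU stage of step 5 converts into 13.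

**Step 7.** Oxidative addition of the hindered, electron-rich aryl chloride may be slow, and the enol ester acrylate may polymerise or transfer its acyl group at 100 °C. The fallback builds the same enol ester by olefination. It sets out from 13 and returns at 17.
- Suzuki–Miyaura vinylation of 13 (CH2=CHBF3K, Pd(OAc)2, SPhos, K2CO3, THF/H2O, 80 °C) would give tert-butyl (2S,3S)-2-(3,4-dimethoxyphenyl)-4-ethenyl-7-methoxy-2,3-dihydro-1-benzofuran-3-carboxylate F7.
- Lemieux–Johnson cleavage (OsO4 cat., NaIO4, 2,6-lutidine, dioxane/H2O) would give tert-butyl (2S,3S)-2-(3,4-dimethoxyphenyl)-4-formyl-7-methoxy-2,3-dihydro-1-benzofuran-3-carboxylate F8.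
- Separately, Rh2(OAc)4-catalysed O–H insertion of methyl 2-diazo-2-(dimethoxyphosphoryl)acetate into (E)-3,4-dimethoxycinnamic acid would give methyl 2-(dimethoxyphosphoryl)-2-{[(2E)-3-(3,4-dimethoxyphenyl)prop-2-enoyl]oxy}acetate F9.
- Horner–Wadsworth–Emmons olefination of F8 with F9 (1,1,3,3-tetramethylguanidine, THF, −78 to 25 °C) would give 17 together with its (1E)-isomer tert-butyl (2S,3S)-4-[(1E)-2-{[(2E)-3-(3,4-dimethoxyphenyl)prop-2-enoyl]oxy}-3-methoxy-3-oxoprop-1-en-1-yl]-2-(3,4-dimethoxyphenyl)-7-methoxy-2,3-dihydro-1-benzofuran-3-carboxylate F10. Both should converge on 18 in step 8.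

**Step 12.** Exhaustive demethylation at high temperature may also cleave the two secondary acyloxy ester links or add HI across the cinnamate. The fallback splits the deprotection into two milder stages. It sets out from 24 and returns at 26.
- The two methyl esters would first be hydrolysed with Me3SnOH (1,2-dichloroethane, 80 °C) to the diacid (2R)-3-[(2S,3S)-3-{[(1R)-1-carboxy-2-(3,4-dimethoxyphenyl)ethoxy]carbonyl}-2-(3,4-dimethoxyphenyl)-7-methoxy-2,3-dihydro-1-benzofuran-4-yl]-2-{[(2E)-3-(3,4-dimethoxyphenyl)prop-2-enoyl]oxy}propanoic acid F11.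
- The seven aryl methyl ethers would then be cleaved with BBr3 (CH2Cl2, −78 to 0 °C; then H2O) to give 26.

## Further compounds

F1 | step 4 | (1S)-2-(2-chloro-6-fluorophenyl)-1-(3,4-dimethoxyphenyl)propane-1,3-diol (C2 epimers) | OCC(c1c(F)cccc1Cl)[C@H](O)c1ccc(OC)c(OC)c1
F2 | step 4 | (1S)-3-{[tert-butyl(dimethyl)silyl]oxy}-2-(2-chloro-6-fluorophenyl)-1-(3,4-dimethoxyphenyl)propan-1-ol (C2 epimers) | CC(C)(C)[Si](C)(C)OCC(c1c(F)cccc1Cl)[C@H](O)c1ccc(OC)c(OC)c1
F3 | step 4 | (2S)-3-({[tert-butyl(dimethyl)silyl]oxy}methyl)-4-chloro-2-(3,4-dimethoxyphenyl)-2,3-dihydro-1-benzofuran-7-ol (C3 epimers) | Clc1ccc(O)c2c1C(CO[Si](C)(C)C(C)(C)C)[C@@H](c1ccc(OC)c(OC)c1)O2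
F4 | step 4 | tert-butyl{[(2S)-4-chloro-2-(3,4-dimethoxyphenyl)-7-methoxy-2,3-dihydro-1-benzofuran-3-yl]methoxy}dimethylsilane (C3 epimers) | Clc1ccc(OC)c2c1C(CO[Si](C)(C)C(C)(C)C)[C@@H](c1ccc(OC)c(OC)c1)O2
F5 | step 4 | [(2S)-4-chloro-2-(3,4-dimethoxyphenyl)-7-methoxy-2,3-dihydro-1-benzofuran-3-yl]methanol (C3 epimers) | Clc1ccc(OC)c2c1C(CO)[C@@H](c1ccc(OC)c(OC)c1)O2
F6 | step 4 | (2S)-4-chloro-2-(3,4-dimethoxyphenyl)-7-methoxy-2,3-dihydro-1-benzofuran-3-carboxylic acid (C3 epimers) | Clc1ccc(OC)c2c1C(C(=O)O)[C@@H](c1ccc(OC)c(OC)c1)O2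
F7 | step 7 | tert-butyl (2S,3S)-2-(3,4-dimethoxyphenyl)-4-ethenyl-7-methoxy-2,3-dihydro-1-benzofuran-3-carboxylate | C=Cc1ccc(OC)c2c1[C@H](C(=O)OC(C)(C)C)[C@@H](c1ccc(OC)c(OC)c1)O2
F8 | step 7 | tert-butyl (2S,3S)-2-(3,4-dimethoxyphenyl)-4-formyl-7-methoxy-2,3-dihydro-1-benzofuran-3-carboxylate | O=Cc1ccc(OC)c2c1[C@H](C(=O)OC(C)(C)C)[C@@H](c1ccc(OC)c(OC)c1)O2
F9 | step 7 | methyl 2-(dimethoxyphosphoryl)-2-{[(2E)-3-(3,4-dimethoxyphenyl)prop-2-enoyl]oxy}acetate | COC(=O)C(OC(=O)/C=C/c1ccc(OC)c(OC)c1)P(=O)(OC)OC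
F10 | step 7 | tert-butyl (2S,3S)-4-[(1E)-2-{[(2E)-3-(3,4-dimethoxyphenyl)prop-2-enoyl]oxy}-3-methoxy-3-oxoprop-1-en-1-yl]-2-(3,4-dimethoxyphenyl)-7-methoxy-2,3-dihydro-1-benzofuran-3-carboxylate | O=C(/C=C/c1ccc(OC)c(OC)c1)O/C(=C/c1ccc(OC)c2c1[C@H](C(=O)OC(C)(C)C)[C@@H](c1ccc(OC)c(OC)c1)O2)C(=O)OC
F11 | step 12 | (2R)-3-[(2S,3S)-3-{[(1R)-1-carboxy-2-(3,4-dimethoxyphenyl)ethoxy]carbonyl}-2-(3,4-dimethoxyphenyl)-7-methoxy-2,3-dihydro-1-benzofuran-4-yl]-2-{[(2E)-3-(3,4-dimethoxyphenyl)prop-2-enoyl]oxy}propanoic acid | O=C(/C=C/c1ccc(OC)c(OC)c1)O[C@H](Cc1ccc(OC)c2c1[C@H](C(=O)O[C@H](Cc1ccc(OC)c(OC)c1)C(=O)O)[C@@H](c1ccc(OC)c(OC)c1)O2)C(=O)O
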